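The earlier runs and the new flask come from a simulation from invented constants, and the scatter is random.

At early times Friday's flask loses free monomer fast, with 32% of its charge left at 0.250 min, and then the loss stops well short of zero.

the same everywhere: free monomer 0.012 M
- Friday's: initiator 86 µM; run made earlier
- Saturday's: initiator 290 µM; run made earlier
- delta: initiator 60 µM; time 5.0 min
- eta: initiator 200 µM; time 5.0 min

| run | time / min | monomer in chains / % | free monomer / % |
|---|---|---|---|
| Friday's | 0.250 | 69 | 32 |
| Friday's | 0.500 | 89 | 10 |
| Friday's | 0.833 | 92 | 6 |
| Friday's | 1.33 | 92 | 6 |
| Friday's | 2.00 | 93 | 9 |
| Friday's | 4.00 | 91 | 7 |
| Saturday's | 0.667 | 92 | 6 |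
| Saturday's | 1.33 | 92 | 9 |
| Saturday's | 2.00 | 93 | 8 |
| Saturday's | 2.50 | 92 | 9 |
| Saturday's | 3.00 | 93 | 8 |
| Saturday's | 4.00 | 94 | 5 |

(each reading ± 1.5 percentage points)

- the average divides the monomer in chains by the number of chains begun, living and dead together
- steps that have been proposed: free monomer + initiator -> living end + monomer in chains; free monomer + living end -> monomer in chains + living end; monomer in chains + living end -> free monomer + living end; initiator -> spent initiator; free monomer -> decomposition product
- the earlier runs do not show the number of chains; that part of a forecast is a guess

- which of the two ends with the longer chains by the average number of monomer units in a chain (chains begun, living or dead) ("neither" if they lie within 10%) (delta / eta / neither)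
- average number of monomer units in a chain (chains begun, living or dead) at the end, delta
- average number of monomer units in a chain (chains begun, living or dead) at the end, eta

What do you follow? The fraction left, not the fraction made. Over the late readings of both runs, free monomer averages 7.30% of its charge.

Does initiator move that level? Not visibly. Saturday's initiator charge is 3.37 times Friday's, yet the late readings average 7.00% in Friday's run and 7.50% in Saturday's, against a scatter of 1.5 percentage points on each reading.

Why should it stop there? Suppose a living end gains units in proportion to [free monomer] and sheds them at a rate that depends on neither [free monomer] nor [monomer in chains]. The two then balance at one [free monomer], and the count of ends cancels. So I carry 0.876 mM: the floor, the [free monomer] at which a living end gains as fast as it sheds. The field calls it the equilibrium monomer concentration.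

Both runs were charged alike, so how do you know it is a concentration and not a fraction? From these runs I don't; it is my assumption about how a living end sheds.

Does delta get there in time? Friday's excess over the floor, from zero time to the first reading, gives a time constant of 0.189 min. If that time constant goes inversely with initiator, delta's is 0.271 min, so 5.0 min is 18.5 time constants.

And the length? Charge minus floor, divided by chains begun. With one chain per initiator, I reckon 185 for delta and 55.6 for eta, so delta ends longer. The chain count is a guess, since the readings do not show it.

The forecast names delta, with 195 for delta and 58 for eta, above my reckoning, and says of its numbers: “I skew the estimates and ranges upward”.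

The flask gives delta, with 193 for delta and 59.8 for eta.

    free monomer + initiator → living end + monomer in chains (k = 34.0 M⁻¹ s⁻¹)
    free monomer + living end → monomer in chains + living end, rate k2*[living end]*[free monomer] (k = 1400 M⁻¹ s⁻¹)
    monomer in chains + living end → free monomer + living end, rate k3*[living end] as long as [monomer in chains] is above zero (k = 1.20 s⁻¹)
    initiator → spent initiator (k = 0.0150 s⁻¹)
    free monomer → decomposition product (k = 7.20 × 10⁻⁶ s⁻¹)

The gap comes from the difference in initiator: eta, given delta's initiator charge, reaches 193 instead of 59.8. The floor still serves in eta, where charge minus floor, divided by its 1.86 × 10⁻⁴ M of living ends, gives 59.7. A neighbour of eta charged with 0.030 M of free monomer should keep 2.92% of it by the floor, and that flask ends with 2.9% left and chains averaging 149 units.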